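Elm was to be read at 3.0 h and alder at 0.80 h, so I wrote this note for whoever took over the bench.

| flask | starting material | second substrate | free enzyme | remark | time |
|---|---|---|---|---|---|
| Saturday's | 0.050 M | 0.25 M | 10 µM | run made earlier |  |
| Sunday's | 0.079 M | 0.25 M | 10 µM | run made earlier |  |
| elm | 0.10 M | 0.250 M | 10 µM |  | 3.0 h |
| alder | 0.060 M | 0.250 M | 10 µM |  | 0.80 h |

- Saturday's (time / min: target / %, starting material / %): 25.0: 10.0, 87.6; 50.0: 18.4, 73.5; 80.0: 26.7, 63.7; 90.0: 32.4, 62.4; 120: 37.6, 52.8
- Sunday's (time / min: target / %, starting material / %): 10.0: 3.4, 93.5; 20.0: 7.6, 88.5; 40.0: 14.9, 82.1; 60.0: 20.4, 71.4; 120: 36.8, 52.6

(scatter of a reading: 1 percentage point)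

- a reading or a percentage of target counts all its forms, free or not
- a reading of starting material is of its free form alone

* which of the two ends with the higher amount of target, in percent of the starting material charged ("neither" if they lie within 2 percentage points) (elm / alder / neither)
* target at the end, in percent of the starting material charged, elm
* target at the end, in percent of the starting material charged, alder

1. Each flask held starting material, second substrate and free enzyme, and I reckoned in fractions of the charge.

2. At their last readings, Saturday's run kept 52.8% of its starting material free and Sunday's kept 52.6%, despite different charges. I therefore treated the loss as pseudo-first-order, with a constant of 0.320 /h.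

3. The same readings gave 0.786 of target per fraction of the charge no longer free; I called this the target share.

4. I expected elm to keep 0.383 free and show 48.6% target, and alder to keep 0.774 free and show 17.8%.

5. I put elm's first answer back in, assuming one second substrate per target, and 0.806 of that charge remained, more than was used. My note therefore said to add none, and my figures stood.

6. The forecast, from the same runs, said elm, with 49% for elm and 18% for alder, holding that “conversion does not depend on starting concentration”.

7. Elm ended at 45.7% and alder at 17.4%, so the answer was elm.

    first complex → loaded enzyme + first product (k = 130 /min)
    starting material + free enzyme ⇌ first complex (K = 3.90 /M, k = 11000 /M/s)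
    starting material + target ⇌ idle adduct, settled at all times (K = 11.0 /M)
    second complex → free enzyme + target (k = 1700 /min)
    second substrate + loaded enzyme ⇌ second complex (K = 28.0 /M, k = 42000 /M/min)

8. In elm, starting material entered first complex while second substrate entered second complex, each step having half its turnover behind it by 1.24 h, with free enzyme at 78.9% of its charge at 1.50 h. Elm's target share came to 0.765, and the 14 percentage points between conversion and target was half of the idle adduct's 28.1%, which counts as two. In the neighbour flask, elm left until 8.0 h, 12.9% of the starting material stayed free and target reached 77.5%, a higher target share of 0.890.

The numbers in the tables are simulated from invented constants; scatter was added.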